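Ring A is not coupled to ring B but grown onto the ring B oxygen. Its contiguous C1 (carboxyl carbon, later CH2OH), C2–Br, C3–O–aryl and C4–OH are disconnected at C2–C3 and C6–C1 into methyl 3-bromopropiolate (C1, C2) and a 1-methoxy-3-silyloxybutadiene (C3–C6) whose C3 terminus already bears the ring B aryloxy group. One cycloaddition–aromatization then delivers the crowded diaryl ether, the C4 phenol and a C2 bromine that lies meta to that phenol and is out of reach of electrophilic substitution. The diene precursor is made from a ring B salicylate by O-alkylation with a preformed bromomethyl β-methoxyvinyl ketone, so no strong base meets the ortho ester.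

Key step: step 7

Remark: 2-hydroxy-3,4-dimethoxybenzoic acid, (E)-1-methoxy-3-(trimethylsilyloxy)buta-1,3-diene and methyl propiolate are taken as purchased. The target is achiral; the two stereocentres of the cycloadduct are transient.

Step 1
Reactants: 1 2-hydroxy-3,4-dimethoxybenzoic acid
Product: 2 methyl 2-hydroxy-3,4-dimethoxybenzoate
Conditions: MeOH, H2SO4 (cat.), reflux
Reagents that add atoms: methanol, SMILES CO
Why: Fischer esterification leaves the hydrogen-bonded phenol untouched, and esterifying before bromination avoids ipso bromodecarboxylation of the salicylic acid.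

Step 2
Reactants: 2 methyl 2-hydroxy-3,4-dimethoxybenzoate
Product: 3 methyl 5-bromo-2-hydroxy-3,4-dimethoxybenzoate
Conditions: NBS (1.0 equiv), MeCN, 0 °C → rt
Reagents that add atoms: N-bromosuccinimide, SMILES O=C1CCC(=O)N1Br
Why: Electrophilic aromatic bromination should go to C5, which is para to the phenol and ortho to the C4 methoxy group, whereas the only other free position (C6) is meta to the phenol and ortho to the ester.

Step 3
Reactants: 4 (E)-1-methoxy-3-(trimethylsilyloxy)buta-1,3-diene
Product: 5 (E)-1-bromo-4-methoxybut-3-en-2-one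
Conditions: NBS (1.0 equiv), THF, −78 → 0 °C; aq. NaHCO3; used at once
Reagents that add atoms: N-bromosuccinimide, SMILES O=C1CCC(=O)N1Br
Why: α-Bromination of a silyl enol ether: the terminal CH2 is the carbon of this dienol ether that reacts with electrophiles (as in Mukaiyama-type additions), and loss of the silyl group returns the ketone with the E enol ether intact.

Step 4
Reactants: 3 methyl 5-bromo-2-hydroxy-3,4-dimethoxybenzoate; 5 (E)-1-bromo-4-methoxybut-3-en-2-one
Product: 6 methyl 5-bromo-3,4-dimethoxy-2-{[(E)-4-methoxy-2-oxobut-3-en-1-yl]oxy}benzoate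
Conditions: K2CO3, acetone, 0 °C → rt
Reagents that add atoms: none
Why: Williamson ether synthesis (SN2) at a primary α-bromo ketone carbon should outrun conjugate addition to the vinylogous ester, and the carbonate base is too weak to drive Claisen closure of the new OCH2 onto the ortho ester.

Step 5
Reactants: 6 methyl 5-bromo-3,4-dimethoxy-2-{[(E)-4-methoxy-2-oxobut-3-en-1-yl]oxy}benzoate
Product: 7 methyl 5-bromo-3,4-dimethoxy-2-{[(1Z,3E)-4-methoxy-2-(trimethylsilyloxy)buta-1,3-dien-1-yl]oxy}benzoate
Conditions: TMSOTf (1.2 equiv), Et3N (2 equiv), Et2O, 0 °C → rt; filtered under Ar, used crude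
Reagents that add atoms: trimethylsilyl trifluoromethanesulfonate, SMILES C[Si](C)(C)OS(=O)(=O)C(F)(F)F
Why: Soft enolization and O-silylation of a β-methoxy enone can only occur at the OCH2 group, so the regiochemistry is unambiguous; the Z enol silane (aryloxy cis to silyloxy) is expected, and this geometry disappears on aromatization in any case.

Step 6
Reactants: 8 methyl propiolate
Product: 9 methyl 3-bromopropiolate
Conditions: NBS (1.1 equiv), AgNO3 (10 mol %), acetone, rt
Reagents that add atoms: N-bromosuccinimide, SMILES O=C1CCC(=O)N1Br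
Why: Silver-catalysed bromination of a terminal alkyne through the silver acetylide, a standard preparation of this 1-bromoalkyne.

Step 7
Reactants: 7 methyl 5-bromo-3,4-dimethoxy-2-{[(1Z,3E)-4-methoxy-2-(trimethylsilyloxy)buta-1,3-dien-1-yl]oxy}benzoate; 9 methyl 3-bromopropiolate
Product: 12 methyl 2-bromo-3-[4-bromo-2,3-dimethoxy-6-(methoxycarbonyl)phenoxy]-4-hydroxybenzoate, via cis-cyclohexadiene cycloadduct 10 (not isolated), via aryl trimethylsilyl ether 11 (not isolated)
Conditions: 9 (1.5 equiv), PhMe, 70 °C, dark; then 1 M HCl, THF, rt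
Reagents that add atoms: none
Why: A normal-electron-demand Diels–Alder reaction in which the diene terminus that becomes C3 (the β-carbon of the silyl enol ether, pushed further by the vinylogous methoxy group) bonds ahead of the other terminus to the bromine-bearing β-carbon of the ynoate (C2), while C6 closes onto C1; it is the established benzannulation of 1-alkoxy-3-silyloxybutadienes with acetylenic esters to 4-hydroxybenzoates, and both 4-oxygenated dienes of this family and 3-bromopropiolates are known cycloaddition partners. Ring A is closed as a six-membered carbocycle by suprafacial [4+2] union of two components, both ring bonds arising in one concerted, asynchronous event. No stereocentre survives, because C3 and C6 of the cis-adduct 10 are both flattened on aromatization. The regioselectivity is secured because the 1-methoxy and 3-silyloxy donors reinforce each other and outweigh the aryloxy group, whose lone pair is drained by the ester- and bromine-substituted ring B. The chemoselectivity of aromatization is secured because the C6 methoxy group departs either by ionization assisted by the silyl enol ether or by E1cB from the ester-conjugated dienolate formed at C3–H, so methanol and not the ring B phenol is expelled, giving aryl silyl ether 11, which dilute acid hydrolyses to phenol 12. The bromine arrives on the alkyne carbon, so C2, wedged between ester and aryloxy group, never has to be brominated.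

Step 8
Reactants: 12 methyl 2-bromo-3-[4-bromo-2,3-dimethoxy-6-(methoxycarbonyl)phenoxy]-4-hydroxybenzoate
Product: 13 methyl 2,5-dibromo-3-[4-bromo-2,3-dimethoxy-6-(methoxycarbonyl)phenoxy]-4-hydroxybenzoate
Conditions: NBS (1.05 equiv), MeCN, 0 °C
Reagents that add atoms: N-bromosuccinimide, SMILES O=C1CCC(=O)N1Br
Why: Electrophilic aromatic bromination should go to C5, the only free position ortho to the new phenol (its para position is C1), while the single C–H of ring B sits on a ring deactivated by an ester and a bromine and carrying no free phenol.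

Step 9
Reactants: 13 methyl 2,5-dibromo-3-[4-bromo-2,3-dimethoxy-6-(methoxycarbonyl)phenoxy]-4-hydroxybenzoate
Product: 14 methyl 2,5-dibromo-3-[4-bromo-2,3-dihydroxy-6-(methoxycarbonyl)phenoxy]-4-hydroxybenzoate
Conditions: BBr3 (6 equiv), CH2Cl2, −78 → 0 °C; then H2O, 0 °C
Reagents that add atoms: none
Why: Lewis acid cleavage of the two aryl methyl ethers (bromide attacks the methyl group of the boron-complexed ether) should spare the diaryl ether, the aryl bromides and, at or below 0 °C, the methyl esters; it is placed before the reduction because BBr3 would turn benzylic alcohols into benzylic bromides.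

Step 10
Reactants: 14 methyl 2,5-dibromo-3-[4-bromo-2,3-dihydroxy-6-(methoxycarbonyl)phenoxy]-4-hydroxybenzoate
Product: 15 {2,5-dibromo-3-[4-bromo-2,3-dihydroxy-6-(hydroxymethyl)phenoxy]-4-hydroxyphenyl}methanol (CNP0104332.0)
Conditions: iBu2AlH (10 equiv), THF, −78 → 0 °C; EtOAc quench, aq. KNaC4H4O6, brought to pH 4–5 cold, no alcohol solvent
Reagents that add atoms: none
Why: Hydride reduction of both esters to primary alcohols after the three phenols are converted in the flask to aluminium phenoxides; iBu2AlH does not touch aryl bromides, and the low temperature and near-neutral, alcohol-free work-up protect the two para-hydroxybenzyl alcohols.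

Compound list
1 | 2-hydroxy-3,4-dimethoxybenzoic acid | COc1ccc(C(=O)O)c(O)c1OC | starting material
2 | methyl 2-hydroxy-3,4-dimethoxybenzoate | COC(=O)c1ccc(OC)c(OC)c1O | intermediate
3 | methyl 5-bromo-2-hydroxy-3,4-dimethoxybenzoate | COC(=O)c1cc(Br)c(OC)c(OC)c1O | intermediate
4 | (E)-1-methoxy-3-(trimethylsilyloxy)buta-1,3-diene | CO/C=C/C(=C)O[Si](C)(C)C | starting material
5 | (E)-1-bromo-4-methoxybut-3-en-2-one | CO/C=C/C(=O)CBr | intermediate
6 | methyl 5-bromo-3,4-dimethoxy-2-{[(E)-4-methoxy-2-oxobut-3-en-1-yl]oxy}benzoate | CO/C=C/C(=O)COc1c(C(=O)OC)cc(Br)c(OC)c1OC | intermediate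
7 | methyl 5-bromo-3,4-dimethoxy-2-{[(1Z,3E)-4-methoxy-2-(trimethylsilyloxy)buta-1,3-dien-1-yl]oxy}benzoate | CO/C=C/C(=C/Oc1c(C(=O)OC)cc(Br)c(OC)c1OC)O[Si](C)(C)C | intermediate
8 | methyl propiolate | C#CC(=O)OC | starting material
9 | methyl 3-bromopropiolate | COC(=O)C#CBr | intermediate
10 | methyl cis-2-bromo-3-[4-bromo-2,3-dimethoxy-6-(methoxycarbonyl)phenoxy]-6-methoxy-4-(trimethylsilyloxy)cyclohexa-1,4-diene-1-carboxylate (racemic; not isolated) | COC(=O)C1=C(Br)[C@@H](Oc2c(C(=O)OC)cc(Br)c(OC)c2OC)C(O[Si](C)(C)C)=C[C@H]1OC | intermediate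
11 | methyl 2-bromo-3-[4-bromo-2,3-dimethoxy-6-(methoxycarbonyl)phenoxy]-4-(trimethylsilyloxy)benzoate (not isolated) | COC(=O)c1ccc(O[Si](C)(C)C)c(Oc2c(C(=O)OC)cc(Br)c(OC)c2OC)c1Br | intermediate
12 | methyl 2-bromo-3-[4-bromo-2,3-dimethoxy-6-(methoxycarbonyl)phenoxy]-4-hydroxybenzoate | COC(=O)c1ccc(O)c(Oc2c(C(=O)OC)cc(Br)c(OC)c2OC)c1Br | intermediate
13 | methyl 2,5-dibromo-3-[4-bromo-2,3-dimethoxy-6-(methoxycarbonyl)phenoxy]-4-hydroxybenzoate | COC(=O)c1cc(Br)c(O)c(Oc2c(C(=O)OC)cc(Br)c(OC)c2OC)c1Br | intermediate
14 | methyl 2,5-dibromo-3-[4-bromo-2,3-dihydroxy-6-(methoxycarbonyl)phenoxy]-4-hydroxybenzoate | COC(=O)c1cc(Br)c(O)c(Oc2c(C(=O)OC)cc(Br)c(O)c2O)c1Br | intermediate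
15 | {2,5-dibromo-3-[4-bromo-2,3-dihydroxy-6-(hydroxymethyl)phenoxy]-4-hydroxyphenyl}methanol | OCc1cc(Br)c(O)c(Oc2c(CO)cc(Br)c(O)c2O)c1Br | target

Total step count: 10. Longest linear sequence: 8 steps (steps 1, 2, 4, 5, 7, 8, 9, 10).

Steps most likely to fail

Step 7. The cycloaddition may be too slow at the doubly substituted C2–C3 bond, so that the heat-sensitive bromoalkyne polymerizes and the silyl dienol ether hydrolyses before they combine. The fallback sets out from 6 and comes back at 12, and replaces the methoxy leaving group by an amino group to give a far more reactive 1-amino-3-silyloxydiene. Dimethylamine (THF, rt) exchanges the methoxy group of 6 by addition–elimination to give the vinylogous amide methyl 5-bromo-2-{[(E)-4-(dimethylamino)-2-oxobut-3-en-1-yl]oxy}-3,4-dimethoxybenzoate F1. Soft enolization (TBSOTf, Et3N, Et2O, 0 °C) gives methyl 5-bromo-2-{[(1Z,3E)-2-(tert-butyldimethylsilyloxy)-4-(dimethylamino)buta-1,3-dien-1-yl]oxy}-3,4-dimethoxybenzoate F2. Dienes of this class add to alkynoates at or below room temperature with the same regiochemistry, so F2 and 9 (THF, 0 °C → rt) should give methyl cis-2-bromo-3-[4-bromo-2,3-dimethoxy-6-(methoxycarbonyl)phenoxy]-4-(tert-butyldimethylsilyloxy)-6-(dimethylamino)cyclohexa-1,4-diene-1-carboxylate F3. HF·pyridine in MeCN then expels dimethylamine to give methyl 2-bromo-3-[4-bromo-2,3-dimethoxy-6-(methoxycarbonyl)phenoxy]-4-(tert-butyldimethylsilyloxy)benzoate F4 and cleaves its silyl ether to 12.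

Step 4. The phenoxide may attack the β-carbon of the vinylogous ester (exchange of methoxide) instead of the bromomethyl carbon, or the bifunctional bromo enone may decompose under base before alkylation is complete. The fallback sets out from 3 and comes back at 7, and carries the β-carbon as an acetal through the alkylation. Purchased 4,4-dimethoxybutan-2-one F5 is converted at its methyl group into the kinetic enol silane 4,4-dimethoxy-2-(trimethylsilyloxy)but-1-ene F6 (LDA, TMSCl, THF, −78 °C) and brominated (NBS, THF, 0 °C) to 1-bromo-4,4-dimethoxybutan-2-one F7. Alkylation of 3 (K2CO3, acetone, rt) gives the keto acetal methyl 5-bromo-2-(4,4-dimethoxy-2-oxobutoxy)-3,4-dimethoxybenzoate F8, which has no Michael acceptor. Excess TMSOTf and Et3N (Et2O, 0 °C → rt) then ionize the acetal, eliminate it to the enol ether and silylate the ketone in the same flask to give 7.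

Step 10. The esters, each para to an aluminium phenoxide, may reduce incompletely. Alternatively, the para-oxido benzylic aluminates may lose oxygen through quinone methides, which leads to over-reduction to methyl groups or to oligomers on work-up. The fallback sets out from 14 and comes back at 15, and masks the phenols during the reduction. Silylation (TBSOTf, 2,6-lutidine, CH2Cl2, 0 °C → rt) gives methyl 2,5-dibromo-3-[4-bromo-2,3-bis(tert-butyldimethylsilyloxy)-6-(methoxycarbonyl)phenoxy]-4-(tert-butyldimethylsilyloxy)benzoate F9. Reduction with iBu2AlH (CH2Cl2, −78 °C) then proceeds on ordinary aryl esters to give {2,5-dibromo-3-[4-bromo-2,3-bis(tert-butyldimethylsilyloxy)-6-(hydroxymethyl)phenoxy]-4-(tert-butyldimethylsilyloxy)phenyl}methanol F10. Fluoride buffered with acetic acid (Bu4NF, AcOH, THF, 0 °C) removes the three silyl groups under near-neutral conditions to give 15.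

Further compounds
F1 | step 7 | methyl 5-bromo-2-{[(E)-4-(dimethylamino)-2-oxobut-3-en-1-yl]oxy}-3,4-dimethoxybenzoate | CN(C)/C=C/C(=O)COc1c(C(=O)OC)cc(Br)c(OC)c1OC
F2 | step 7 | methyl 5-bromo-2-{[(1Z,3E)-2-(tert-butyldimethylsilyloxy)-4-(dimethylamino)buta-1,3-dien-1-yl]oxy}-3,4-dimethoxybenzoate | CN(C)/C=C/C(=C/Oc1c(C(=O)OC)cc(Br)c(OC)c1OC)O[Si](C)(C)C(C)(C)C
F3 | step 7 | methyl cis-2-bromo-3-[4-bromo-2,3-dimethoxy-6-(methoxycarbonyl)phenoxy]-4-(tert-butyldimethylsilyloxy)-6-(dimethylamino)cyclohexa-1,4-diene-1-carboxylate (racemic) | COC(=O)C1=C(Br)[C@@H](Oc2c(C(=O)OC)cc(Br)c(OC)c2OC)C(O[Si](C)(C)C(C)(C)C)=C[C@H]1N(C)C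
F4 | step 7 | methyl 2-bromo-3-[4-bromo-2,3-dimethoxy-6-(methoxycarbonyl)phenoxy]-4-(tert-butyldimethylsilyloxy)benzoate | COC(=O)c1ccc(O[Si](C)(C)C(C)(C)C)c(Oc2c(C(=O)OC)cc(Br)c(OC)c2OC)c1Br
F5 | step 4 | 4,4-dimethoxybutan-2-one (purchased) | CC(=O)CC(OC)OC
F6 | step 4 | 4,4-dimethoxy-2-(trimethylsilyloxy)but-1-ene | C=C(CC(OC)OC)O[Si](C)(C)C
F7 | step 4 | 1-bromo-4,4-dimethoxybutan-2-one | BrCC(=O)CC(OC)OC
F8 | step 4 | methyl 5-bromo-2-(4,4-dimethoxy-2-oxobutoxy)-3,4-dimethoxybenzoate | COC(CC(=O)COc1c(C(=O)OC)cc(Br)c(OC)c1OC)OC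
F9 | step 10 | methyl 2,5-dibromo-3-[4-bromo-2,3-bis(tert-butyldimethylsilyloxy)-6-(methoxycarbonyl)phenoxy]-4-(tert-butyldimethylsilyloxy)benzoate | COC(=O)c1cc(Br)c(O[Si](C)(C)C(C)(C)C)c(Oc2c(C(=O)OC)cc(Br)c(O[Si](C)(C)C(C)(C)C)c2O[Si](C)(C)C(C)(C)C)c1Br
F10 | step 10 | {2,5-dibromo-3-[4-bromo-2,3-bis(tert-butyldimethylsilyloxy)-6-(hydroxymethyl)phenoxy]-4-(tert-butyldimethylsilyloxy)phenyl}methanol | OCc1cc(Br)c(O[Si](C)(C)C(C)(C)C)c(Oc2c(CO)cc(Br)c(O[Si](C)(C)C(C)(C)C)c2O[Si](C)(C)C(C)(C)C)c1Br
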